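**Plan**

- Retrosynthesis: cut the C15–O acyl bond (esterification), C8=C17 (Wittig), C9–C11 (Negishi coupling at a C9 enol triflate), then both ring-A bonds C1–C10 and C3–C4 together (one-pot [3+3] annulation with a C1–C3 dihalide), and last C4–C5 (Michael addition to carvone).
- Enabling feature: in ring A, C10 and C4 flank C5 and are both carbanion sites. C10 is α to a ring-B C9 carbonyl, and C4 is α to C19, which is carried as a nitrile. A 1,3-dielectrophile can therefore bridge them. The C9 carbonyl is a helper that later becomes the enol triflate for the side chain; the C7 isopropenyl group of carvone steers C5 and is then excised.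
- Forward order: ring B from (S)-carvone, Michael addition, ring A by the annulation (trans-decalin), C7 dealkenylation, side chain at C9, C8 ketone, methylenation, then nitrile to aldehyde, esterification and oxidation to the C19 acid.
- Stereochemistry: C5 from carvone (attack anti to isopropenyl); C10 by alkylation anti to the C5 branch; C4 by the axial preference of the nitrile in the ring closure; C9 by hydroboration anti to the C10 methyl; C13 from (R)-3-methylglutaric acid monomethyl ester; the acyl centre from (R)-2-methylbutanoic acid.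

Key step: step 2

Remark: labdane numbering (C1–C20; ring A = C1–C5 and C10, ring B = C5–C10) is used for locants in the text; compounds 1, 15 and 25 are taken as commercial single enantiomers.

**Step 1**
Reactants: 1 (S)-carvone; 2 propanenitrile
Product: 5 2-[(1R,5S)-2-methyl-5-(prop-1-en-2-yl)-3-(trimethylsilyloxy)cyclohex-2-en-1-yl]propanenitrile (both epimers at the nitrile α-carbon), via 2-lithiopropanenitrile 3 (not isolated), via lithium enolate 4 (not isolated)
Conditions: 2, LiN(i-Pr)2, THF, −78 °C; 1, DMPU, −78 → −30 °C; Me3SiCl, −78 → 0 °C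
Reagents that add atoms: chlorotrimethylsilane, C[Si](C)(C)Cl
Why: Michael addition of the metalated nitrile (1,4- over 1,2-addition should be favoured by the ion-pair-separating cosolvent and by equilibration) should occur on the enone face anti to the isopropenyl group, which sets C5, the epimer mixture at C4 being irrelevant because C4 is planarised later, and O-silylation stores the regiodefined C9/C10 enolate.

**Step 2**
Reactants: 5 silyl enol ether; 6 1-chloro-3-iodopropane
Product: 10 (1R,4aR,7S,8aR)-1,4a-dimethyl-5-oxo-7-(prop-1-en-2-yl)decahydronaphthalene-1-carbonitrile, via potassium enolate 7 (not isolated), via chloropropyl ketone 8 (not isolated), via dilithio nitrile enolate 9 (not isolated)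
Conditions: KOt-Bu, THF, −20 °C; 6, −20 → 0 °C; then LiN(i-Pr)2 (2.3 equiv), THF, −78 → 20 °C; aq. NH4Cl
Reagents that add atoms: none
Why: KOt-Bu should cleave the O–Si bond of 5 to release the tetrasubstituted C9/C10 potassium enolate 7 with its regiochemistry intact, and this should be C-alkylated at C10 by the iodide terminus of 6 (SN2, chloride untouched), the electrophile entering axially on the face anti to the C5 branch so that C10 is set with C1 trans to C4 on ring B. LiN(i-Pr)2 should then remove H-8 (masking the ketone as its lithium enolate) and H-4, and the lithiated nitrile should displace chloride at C3 in a 6-exo-tet closure; ring A can then only form trans-fused, because its two anchoring bonds C5–C4 and C10–C1 are trans-diequatorial on ring B. The closest known reaction types are the regiospecific alkylation of enolates released from silyl enol ethers and the cycloalkylation of metalated nitriles by ω-chloroalkyl chains. C4 is controlled in the planar keteniminate: in the chair transition state the rod-like nitrile should take the axial site syn to the axial C10 methyl and the bulkier methyl the equatorial site, placing the C19 carbon axial as in the target. The step needs selectivity between the two halides, between C- and O-alkylation, and between the nitrile anion and the C8 enolate in the closure; these should be secured by the iodide/chloride reactivity gap, by the soft iodide electrophile, and by the much higher nucleophilicity of a lithiated nitrile than of a lithium ketone enolate toward a primary chloride below 20 °C.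

**Step 3**
Reactants: 10
Product: 12 (1R,4aR,8aR)-1,4a-dimethyl-5-oxodecahydronaphthalene-1-carbonitrile, via methoxy hydroperoxide 11 (not isolated)
Conditions: O3, MeOH, −78 °C; then FeSO4·7H2O, PhSH, −78 → 20 °C
Reagents that add atoms: none
Why: Ozonolysis in methanol should turn the isopropenyl group into an α-methoxy hydroperoxide, which divalent iron reduces to an alkoxyl radical that undergoes β-scission to methyl acetate and a C7 radical quenched by hydrogen transfer from the thiol (hydrodealkenylation), and no stereocentre arises because C7 becomes a methylene group.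

**Step 4**
Reactants: 12
Product: 14 (4aR,5R,8aR)-5-cyano-5,8a-dimethyl-3,4,4a,5,6,7,8,8a-octahydronaphthalen-1-yl trifluoromethanesulfonate, via potassium enolate 13 (not isolated)
Conditions: KN(SiMe3)2, THF, −78 °C; PhNTf2, −78 → 0 °C
Reagents that add atoms: N-phenylbis(trifluoromethanesulfonimide), O=S(=O)(N(c1ccccc1)S(=O)(=O)C(F)(F)F)C(F)(F)F
Why: Enol triflate formation should be regiospecific because C10 is quaternary, so the ketone can enolise only towards C8, and O-sulfonylation of that enolate gives the C8=C9 triflate without touching a stereocentre.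

**Step 5**
Reactants: 15 (R)-3-methylglutaric acid monomethyl ester
Product: 16 methyl (3R)-5-hydroxy-3-methylpentanoate
Conditions: BH3·SMe2, THF, 0 → 20 °C; MeOH quench; used crude
Reagents that add atoms: none
Why: Chemoselective borane reduction should convert the carboxylic acid (via its acyloxyborane) much faster than the ester, which differentiates the two arms of the glutarate and leaves the future C13 centre untouched.

**Step 6**
Reactants: 16
Product: 17 methyl (3S)-5-iodo-3-methylpentanoate
Conditions: I2, PPh3, imidazole, CH2Cl2, 0 → 20 °C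
Reagents that add atoms: iodine, [I][I]
Why: Appel-type iodination should replace the primary hydroxyl by iodide through the alkoxyphosphonium salt before lactonisation can compete, the descriptor changing only through the priority rules.

**Step 7**
Reactants: 17 iodo ester; 14 enol triflate
Product: 19 methyl (3R)-5-[(4aS,5R,8aR)-5-cyano-5,8a-dimethyl-3,4,4a,5,6,7,8,8a-octahydronaphthalen-1-yl]-3-methylpentanoate, via alkylzinc iodide 18 (not isolated)
Conditions: 17, Zn dust (activated by BrCH2CH2Br, Me3SiCl), DMA, 40 °C; then 14, PdCl2(dppf) (5 mol %), THF/DMA, 60 °C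
Reagents that add atoms: none
Why: Negishi coupling: zinc should insert into the primary C–I bond to give an ester-tolerant alkylzinc iodide, which zerovalent palladium generated from PdCl2(dppf) joins to the enol triflate (oxidative addition, transmetalation, reductive elimination outpacing β-hydride elimination with the wide-bite-angle ligand), forming C9–C11 with no stereocentre involved.

**Step 8**
Reactants: 19
Product: 21 methyl (3R)-5-[(1S,2S,4aS,5R,8aR)-5-cyano-2-hydroxy-5,8a-dimethyldecahydronaphthalen-1-yl]-3-methylpentanoate, via alkylborane 20 (not isolated)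
Conditions: BH3·SMe2, THF, 0 → 20 °C; then H2O2, aq. NaOAc, 0 → 20 °C
Reagents that add atoms: hydrogen peroxide, OO
Why: Hydroboration–oxidation should place boron on the less substituted C8 and hydrogen on C9 in a syn addition from the face opposite the axial C10 methyl, which sets C9 with H-9 anti to C20 (side chain equatorial, as in the target), the alkene reacting much faster than nitrile or ester at this temperature and the C–B bond being oxidised with retention.

**Step 9**
Reactants: 21
Product: 22 methyl (3R)-5-[(1S,4aS,5R,8aR)-5-cyano-5,8a-dimethyl-2-oxodecahydronaphthalen-1-yl]-3-methylpentanoate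
Conditions: Dess–Martin periodinane, CH2Cl2, 20 °C
Reagents that add atoms: none
Why: Dess–Martin oxidation of the secondary alcohol should give the C8 ketone under non-basic conditions, and C9 already carries the thermodynamically preferred equatorial side chain so it is not at risk.

**Step 10**
Reactants: 22
Product: 23 methyl (3R)-5-[(1R,4aS,5R,8aS)-5-cyano-5,8a-dimethyl-2-methylidenedecahydronaphthalen-1-yl]-3-methylpentanoate
Conditions: Ph3PCH3Br, KOt-Bu, THF, 0 → 45 °C
Reagents that add atoms: methyltriphenylphosphonium bromide, C[P+](c1ccccc1)(c1ccccc1)c1ccccc1.[Br-]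
Why: Wittig methylenation: the unstabilised ylide should attack the ketone much faster than the ester or the fully substituted nitrile and install the C8=C17 exocyclic alkene, any reversible enolisation towards C9 returning the same equatorial epimer.

**Step 11**
Reactants: 23
Product: 24 (1R,4aS,5R,8aS)-5-[(3R)-5-hydroxy-3-methylpentyl]-1,4a-dimethyl-6-methylidenedecahydronaphthalene-1-carbaldehyde
Conditions: i-Bu2AlH (5 equiv), toluene, −78 → 20 °C; then 1 M HCl, THF, 0 °C
Reagents that add atoms: water, O
Why: Hydride reduction with i-Bu2AlH should take the ester to the primary alcohol while the hindered nitrile accepts one hydride to give an N-aluminated aldimine that is hydrolysed to the aldehyde on work-up (nitrile-to-aldehyde reduction), and no stereocentre is affected because C4 is quaternary.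

**Step 12**
Reactants: 24; 25 (R)-2-methylbutanoic acid
Product: 26 (3R)-5-[(1R,4aS,5R,8aS)-5-formyl-5,8a-dimethyl-2-methylidenedecahydronaphthalen-1-yl]-3-methylpentyl (2R)-2-methylbutanoate
Conditions: DCC, DMAP (cat.), CH2Cl2, 0 → 20 °C
Reagents that add atoms: none
Why: Steglich esterification should acylate the only hydroxyl group under near-neutral conditions that do not epimerise the α-centre of the acid, the non-enolisable neopentyl aldehyde being inert.

**Step 13**
Reactants: 26
Product: 27 (1R,4aS,5R,8aS)-1,4a-dimethyl-6-methylidene-5-[(3R)-3-methyl-5-{[(2R)-2-methylbutanoyl]oxy}pentyl]decahydronaphthalene-1-carboxylic acid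
Conditions: NaClO2, NaH2PO4, 2-methylbut-2-ene, t-BuOH/H2O, 20 °C
Reagents that add atoms: sodium chlorite (NaClO2), [Na+].[O-]Cl=O
Why: Pinnick oxidation should convert the hindered aldehyde into the C19 carboxylic acid at buffered pH, the alkene scavenger removing hypochlorous acid so that the exocyclic alkene and the ester survive and no stereocentre is touched.

**Compound list**

1 | (S)-carvone, (5S)-2-methyl-5-(prop-1-en-2-yl)cyclohex-2-en-1-one | CC1=CC[C@@H](CC1=O)C(C)=C | starting material
2 | propanenitrile | CCC#N | starting material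
3 | 2-lithiopropanenitrile | CC([Li])C#N | intermediate
4 | lithium (3R,5S)-3-(1-cyanoethyl)-2-methyl-5-(prop-1-en-2-yl)cyclohex-1-en-1-olate | C1[C@@H](C(C)=C)C[C@H](C(C)C#N)C(C)=C1O[Li] | intermediate
5 | 2-[(1R,5S)-2-methyl-5-(prop-1-en-2-yl)-3-(trimethylsilyloxy)cyclohex-2-en-1-yl]propanenitrile | C1[C@@H](C(C)=C)C[C@H](C(C)C#N)C(C)=C1O[Si](C)(C)C | intermediate
6 | 1-chloro-3-iodopropane | ClCCCI | starting material
7 | potassium (3R,5S)-3-(1-cyanoethyl)-2-methyl-5-(prop-1-en-2-yl)cyclohex-1-en-1-olate | C1[C@@H](C(C)=C)C[C@H](C(C)C#N)C(C)=C1O[K] | intermediate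
8 | 2-[(1R,2R,5S)-2-(3-chloropropyl)-2-methyl-3-oxo-5-(prop-1-en-2-yl)cyclohexyl]propanenitrile | C1[C@@H](C(C)=C)C[C@H](C(C)C#N)[C@@](C)(CCCCl)C1=O | intermediate
9 | dilithio derivative of 8 (lithium enolate towards C8, lithiated nitrile at C4) | C1[C@@H](C(C)=C)C[C@H](C(C)([Li])C#N)[C@@](C)(CCCCl)C(O[Li])=1 | intermediate
10 | (1R,4aR,7S,8aR)-1,4a-dimethyl-5-oxo-7-(prop-1-en-2-yl)decahydronaphthalene-1-carbonitrile (trans-decalin; nitrile axial, cis to the C10 methyl) | C1[C@@H](C(C)=C)C[C@H]2[C@@](C)(CCC[C@@]2(C)C#N)C1=O | intermediate
11 | (1R,4aR,7S,8aR)-7-(1-hydroperoxy-1-methoxyethyl)-1,4a-dimethyl-5-oxodecahydronaphthalene-1-carbonitrile | C1[C@@H](C(C)(OC)OO)C[C@H]2[C@@](C)(CCC[C@@]2(C)C#N)C1=O | intermediate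
12 | (1R,4aR,8aR)-1,4a-dimethyl-5-oxodecahydronaphthalene-1-carbonitrile | C1CC[C@H]2[C@@](C)(CCC[C@@]2(C)C#N)C1=O | intermediate
13 | potassium enolate of 12 (C8=C9–OK) | C1CC[C@H]2[C@@](C)(CCC[C@@]2(C)C#N)C(O[K])=1 | intermediate
14 | (4aR,5R,8aR)-5-cyano-5,8a-dimethyl-3,4,4a,5,6,7,8,8a-octahydronaphthalen-1-yl trifluoromethanesulfonate | C1CC[C@H]2[C@@](C)(CCC[C@@]2(C)C#N)C(OS(=O)(=O)C(F)(F)F)=1 | intermediate
15 | (R)-3-methylglutaric acid monomethyl ester, (3R)-5-methoxy-3-methyl-5-oxopentanoic acid | OC(=O)C[C@@H](C)CC(=O)OC | starting material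
16 | methyl (3R)-5-hydroxy-3-methylpentanoate | OCC[C@@H](C)CC(=O)OC | intermediate
17 | methyl (3S)-5-iodo-3-methylpentanoate | ICC[C@@H](C)CC(=O)OC | intermediate
18 | [(3S)-5-methoxy-3-methyl-5-oxopentyl]zinc iodide | I[Zn]CC[C@@H](C)CC(=O)OC | intermediate
19 | methyl (3R)-5-[(4aS,5R,8aR)-5-cyano-5,8a-dimethyl-3,4,4a,5,6,7,8,8a-octahydronaphthalen-1-yl]-3-methylpentanoate | C1CC[C@H]2[C@@](C)(CCC[C@@]2(C)C#N)C(CC[C@@H](C)CC(=O)OC)=1 | intermediate
20 | C8 alkylborane of 19 (boron at C8 and hydrogen at C9 syn, both anti to the C10 methyl) | B[C@H]1CC[C@H]2[C@@](C)(CCC[C@@]2(C)C#N)[C@@H]1CC[C@@H](C)CC(=O)OC | intermediate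
21 | methyl (3R)-5-[(1S,2S,4aS,5R,8aR)-5-cyano-2-hydroxy-5,8a-dimethyldecahydronaphthalen-1-yl]-3-methylpentanoate | O[C@H]1CC[C@H]2[C@@](C)(CCC[C@@]2(C)C#N)[C@@H]1CC[C@@H](C)CC(=O)OC | intermediate
22 | methyl (3R)-5-[(1S,4aS,5R,8aR)-5-cyano-5,8a-dimethyl-2-oxodecahydronaphthalen-1-yl]-3-methylpentanoate | O=C1CC[C@H]2[C@@](C)(CCC[C@@]2(C)C#N)[C@@H]1CC[C@@H](C)CC(=O)OC | intermediate
23 | methyl (3R)-5-[(1R,4aS,5R,8aS)-5-cyano-5,8a-dimethyl-2-methylidenedecahydronaphthalen-1-yl]-3-methylpentanoate | C=C1CC[C@H]2[C@@](C)(CCC[C@@]2(C)C#N)[C@@H]1CC[C@@H](C)CC(=O)OC | intermediate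
24 | (1R,4aS,5R,8aS)-5-[(3R)-5-hydroxy-3-methylpentyl]-1,4a-dimethyl-6-methylidenedecahydronaphthalene-1-carbaldehyde | C=C1CC[C@H]2[C@@](C)(CCC[C@@]2(C)C=O)[C@@H]1CC[C@@H](C)CCO | intermediate
25 | (R)-2-methylbutanoic acid | CC[C@@H](C)C(=O)O | starting material
26 | (3R)-5-[(1R,4aS,5R,8aS)-5-formyl-5,8a-dimethyl-2-methylidenedecahydronaphthalen-1-yl]-3-methylpentyl (2R)-2-methylbutanoate | C=C1CC[C@H]2[C@@](C)(CCC[C@@]2(C)C=O)[C@@H]1CC[C@@H](C)CCOC(=O)[C@H](C)CC | intermediate
27 | (1R,4aS,5R,8aS)-1,4a-dimethyl-6-methylidene-5-[(3R)-3-methyl-5-{[(2R)-2-methylbutanoyl]oxy}pentyl]decahydronaphthalene-1-carboxylic acid | C=C1CC[C@H]2[C@@](C)(CCC[C@@]2(C)C(=O)O)[C@@H]1CC[C@@H](C)CCOC(=O)[C@H](C)CC | target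

**Count**

Total step count: 13. Longest linear sequence: 11 steps (steps 1–4 and 7–13, from 1); steps 5 and 6 prepare the side-chain fragment.

**Steps most likely to fail**

1. Step 2. Proton transfer between enolate 7 and the alkylated ketone could erode the regiocontrol of the first alkylation, and O-alkylation could compete. In the closure, the C8 enolate could attack the chloride in a bridging alkylation, HCl could be eliminated, or the axial preference of the nitrile could be too small, giving the C4 epimer. Fallback: the one-pot sequence is stopped after the first alkylation and chloropropyl ketone 8 is isolated. Its ketone is masked by kinetic enolisation towards C8 (KN(SiMe3)2, t-BuMe2SiCl, THF, −78 °C) as tert-butyldimethylsilyl enol ether F1. H-4 is then the only acidic site; it is removed with LiN(i-Pr)2 and the nitrile anion cyclises onto the chloride to give bicyclic silyl enol ether F2. Aqueous HCl in THF unmasks the ketone, and the route is rejoined at 10.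

2. Step 1. The lithiated nitrile could add 1,2 to the carbonyl group or deprotonate carvone instead of adding in the conjugate sense. Fallback: setting out from 1, base-catalysed Michael addition of the doubly stabilised anion of ethyl 2-cyanopropanoate (cat. KOt-Bu, t-BuOH/THF) should give cyano ester F3 by 1,4-addition only, again anti to the isopropenyl group. Krapcho dealkoxycarbonylation (LiCl, wet DMSO, 150 °C) then gives keto nitrile F4. Silylation under equilibrating conditions (Me3SiCl, NaI, Et3N, MeCN) gives the more substituted silyl enol ether, and the route is rejoined at 5.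

3. Step 8. Hydroboration of the hindered trisubstituted alkene could be slow enough for borane to reduce the nitrile or the ester, or addition could occur from the wrong face. Fallback: setting out from 19, epoxidation with m-chloroperbenzoic acid on the face anti to the C10 methyl gives epoxide F5. BF3·OEt2 opens it at the tertiary C9 and a 1,2-hydride shift from C8 (Meinwald rearrangement) gives the C8 ketone. Its C9 centre is equilibrated with DBU to the equatorial side-chain epimer, and the route is rejoined at 22, bypassing 21.

**Further compounds**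

F1 | step 2 | 2-[(1R,2R,5S)-3-(tert-butyldimethylsilyloxy)-2-(3-chloropropyl)-2-methyl-5-(prop-1-en-2-yl)cyclohex-3-en-1-yl]propanenitrile | C1[C@@H](C(C)=C)C[C@H](C(C)C#N)[C@@](C)(CCCCl)C(O[Si](C)(C)C(C)(C)C)=1
F2 | step 2 | (1R,4aR,7S,8aR)-5-(tert-butyldimethylsilyloxy)-1,4a-dimethyl-7-(prop-1-en-2-yl)-1,2,3,4,4a,7,8,8a-octahydronaphthalene-1-carbonitrile | C1[C@@H](C(C)=C)C[C@H]2[C@@](C)(CCC[C@@]2(C)C#N)C(O[Si](C)(C)C(C)(C)C)=1
F3 | step 1 | ethyl 2-cyano-2-[(1S,5S)-2-methyl-3-oxo-5-(prop-1-en-2-yl)cyclohexyl]propanoate | C1[C@@H](C(C)=C)C[C@H](C(C)(C#N)C(=O)OCC)C(C)C1=O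
F4 | step 1 | 2-[(1R,5S)-2-methyl-3-oxo-5-(prop-1-en-2-yl)cyclohexyl]propanenitrile | C1[C@@H](C(C)=C)C[C@H](C(C)C#N)C(C)C1=O
F5 | step 8 | 8,9-epoxide of 19 (oxygen anti to the C10 methyl) | O1[C@H]2CC[C@H]3[C@@](C)(CCC[C@@]3(C)C#N)[C@@]12CC[C@@H](C)CC(=O)OC
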